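**Retrosynthetic overview**
- Feature: ring A is a 1,4-quinone in which the C1 and C4 carbonyls flank a C2=C3 unit that carries only the C1' side chain (at C2) and a hydrogen (at C3); it is fused at C4a–C8a to the symmetrical 5,8-dioxygenated ring B.
- Key disconnection: C1–C2 and C3–C4. A terminal alkyne that already holds the (R)-C1' ester is inserted between the two acyl carbons of 3,6-dimethoxybenzocyclobutene-1,2-dione through a phthaloylcobalt metallacycle. Ring B is present from the start and ring A is closed last.
- Dione: benzyne/ketene acetal [2+2] from 2-bromo-1,4-dimethoxybenzene, ketal hydrolysis, gem-dibromination, hydrolysis.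
- Alkyne: Weinreb amide of 4-methylpent-3-enoic acid, silyl ynone, asymmetric transfer hydrogenation (sets C1'), C-desilylation, Steglich esterification with O-triethylsilyl 3-hydroxy-3-methylbutanoic acid.
- End game: cleavage of the two peri methyl ethers with MgI2·OEt2, then removal of the silyl group.

Key step: step 11

Remark: the target is a naphthazarin whose two tautomers interconvert rapidly; it is written, as in the given structure, with the side chain on the quinone ring.
Remark: the sense of induction in step 7 is assigned by analogy with alkyl alkynyl ketones, for which the (S,S) ligand leads to the (S) carbinol when the alkynyl group outranks the alkyl group; the (R,R) ligand is therefore chosen.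

**Step 1**
Reactants: 1 2-bromo-1,4-dimethoxybenzene; 2 1,1-dimethoxyethene
Product: 4 3,6-dimethoxybenzocyclobuten-1(2H)-one dimethyl ketal (1,1,3,6-tetramethoxy-1,2-dihydrocyclobutabenzene), via 3,6-dimethoxybenzyne 3 (not isolated)
Conditions: NaNH2 (3 equiv), 2 (2.5 equiv), THF, reflux
Reagents that add atoms: none
Why: NaNH2 removes H-3 (between Br and OMe) and bromide leaves to give the symmetrical aryne 3, which should undergo the known stepwise aryne/ketene acetal [2+2] cycloaddition, with regiochemistry made irrelevant by the symmetry of 3.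

**Step 2**
Reactants: 4 3,6-dimethoxybenzocyclobuten-1(2H)-one dimethyl ketal
Product: 5 3,6-dimethoxybenzocyclobuten-1(2H)-one
Conditions: 1 M HCl (aq), THF, rt
Reagents that add atoms: water, O
Why: Acid-catalysed ketal hydrolysis, which for this strained ketal should proceed in dilute acid at room temperature without touching the aryl methyl ethers.

**Step 3**
Reactants: 5 3,6-dimethoxybenzocyclobuten-1(2H)-one
Product: 6 2,2-dibromo-3,6-dimethoxybenzocyclobuten-1(2H)-one
Conditions: NBS (2.2 equiv), (PhCO2)2 (cat.), CCl4, reflux, hν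
Reagents that add atoms: N-bromosuccinimide, O=C1CCC(=O)N1Br
Why: Wohl–Ziegler radical bromination: the C2 methylene is both benzylic and alpha to the carbonyl, so both hydrogens should be replaced under non-polar radical-chain conditions that disfavour ionic bromination of the ring.

**Step 4**
Reactants: 6 2,2-dibromo-3,6-dimethoxybenzocyclobuten-1(2H)-one
Product: 7 3,6-dimethoxybenzocyclobutene-1,2-dione
Conditions: AgOCOCF3 (2.2 equiv), MeCN–H2O, rt → 50 °C
Reagents that add atoms: water, O
Why: Silver-assisted hydrolysis of a benzylic gem-dibromide, helped by the ortho methoxy group that stabilises the developing cation, should unveil the second carbonyl.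

**Step 5**
Reactants: 8 4-methylpent-3-enoic acid
Product: 9 N-methoxy-N,4-dimethylpent-3-enamide
Conditions: CDI, CH2Cl2, rt; then MeNHOMe·HCl, rt
Reagents that add atoms: N,O-dimethylhydroxylamine hydrochloride, CNOC.Cl
Why: Weinreb amide formation through the acyl imidazolide, under near-neutral conditions that should leave the β,γ-alkene out of conjugation.

**Step 6**
Reactants: 9 N-methoxy-N,4-dimethylpent-3-enamide; 10 ethynyltrimethylsilane
Product: 12 6-methyl-1-(trimethylsilyl)hept-5-en-1-yn-3-one, via lithium (trimethylsilyl)acetylide 11 (not isolated)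
Conditions: 10, n-BuLi, THF, −78 °C; then 9, −78 → −20 °C; cold aq. NH4Cl
Reagents that add atoms: none
Why: Weinreb ketone synthesis: the acetylide adds once to give a chelated tetrahedral intermediate that collapses to the ynone only on the cold, weakly acidic quench, which should prevent over-addition and migration of the alkene into conjugation.

**Step 7**
Reactants: 12 6-methyl-1-(trimethylsilyl)hept-5-en-1-yn-3-one
Product: 13 (R)-6-methyl-1-(trimethylsilyl)hept-5-en-1-yn-3-ol
Conditions: Ru[(R,R)-TsNCH(Ph)CH(Ph)NH](p-cymene) (1 mol %), i-PrOH, rt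
Reagents that add atoms: none
Why: Noyori asymmetric transfer hydrogenation of an alkynyl ketone: the bifunctional divalent ruthenium hydride delivers hydrogen to the carbonyl face fixed by the (R,R)-diamine, with the alkynyl group taking the place an aryl group normally occupies, which should set the (R) carbinol and leave alkyne and alkene unreduced.

**Step 8**
Reactants: 13 (R)-6-methyl-1-(trimethylsilyl)hept-5-en-1-yn-3-ol
Product: 14 (R)-6-methylhept-5-en-1-yn-3-ol
Conditions: K2CO3 (0.2 equiv), MeOH, 0 °C → rt
Reagents that add atoms: none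
Why: Base-catalysed methanolysis of the alkynyl C–Si bond (protodesilylation), which does not involve the carbinol centre.

**Step 9**
Reactants: 15 3-hydroxy-3-methylbutanoic acid
Product: 17 3-methyl-3-(triethylsilyloxy)butanoic acid, via triethylsilyl 3-methyl-3-(triethylsilyloxy)butanoate 16 (not isolated)
Conditions: TESOTf (2.3 equiv), 2,6-lutidine, CH2Cl2, 0 °C; then K2CO3 (cat.), MeOH–H2O, 0 °C; pH 5 work-up
Reagents that add atoms: triethylsilyl trifluoromethanesulfonate, CC[Si](CC)(CC)OS(=O)(=O)C(F)(F)F
Why: Silylation of both the tertiary hydroxyl and the carboxyl group with the reactive silyl triflate, followed by selective solvolysis of the much more labile silyl ester.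

**Step 10**
Reactants: 14 (R)-6-methylhept-5-en-1-yn-3-ol; 17 3-methyl-3-(triethylsilyloxy)butanoic acid
Product: 18 (R)-6-methylhept-5-en-1-yn-3-yl 3-methyl-3-(triethylsilyloxy)butanoate
Conditions: DCC, DMAP (cat.), CH2Cl2, 0 °C → rt
Reagents that add atoms: none
Why: Steglich esterification, in which acylation takes place at oxygen so that the (R) centre is retained.

**Step 11**
Reactants: 7 3,6-dimethoxybenzocyclobutene-1,2-dione; 18 (R)-6-methylhept-5-en-1-yn-3-yl 3-methyl-3-(triethylsilyloxy)butanoate
Product: 21 (R)-1-(5,8-dimethoxy-1,4-dioxo-1,4-dihydronaphthalen-2-yl)-4-methylpent-3-en-1-yl 3-methyl-3-(triethylsilyloxy)butanoate, via chlorobis(triphenylphosphine)(3,6-dimethoxyphthaloyl)cobalt 19 (not isolated), via chloro(dimethylglyoxime)(pyridine)(3,6-dimethoxyphthaloyl)cobalt 20 (not isolated)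
Conditions: ClCo(PPh3)3 (1.05 equiv), PhCl, rt → 40 °C, Ar; then dimethylglyoxime, pyridine, rt, evaporate; then 18 (1.2 equiv), CoCl2·6H2O, ClCH2CH2Cl, rt → 60 °C
Reagents that add atoms: none
Why: Monovalent cobalt in ClCo(PPh3)3 should add oxidatively across the strained acyl–acyl bond of 7 to give the five-membered phthaloyl metallacycle 19 of trivalent cobalt, and exchange of the phosphines for dimethylglyoxime and pyridine gives the octahedral complex 20, in which the mild Lewis acid CoCl2·6H2O opens a coordination site. The terminal alkyne of 18 then binds and inserts into one cobalt–acyl bond (forming C1–C2), and C–C reductive elimination from the resulting seven-membered acyl(vinyl)cobalt ring forms C3–C4; this is the known naphthoquinone synthesis from benzocyclobutenediones and alkynes through phthaloylcobalt complexes. Ring A is closed as a formal [4+2] annulation, by migratory insertion followed by reductive elimination at the metal, and arrives directly at the quinone oxidation level. No stereocentre is created, and the existing C1' centre should survive because the medium is near neutral and no electron-rich arene is present to help ionise the propargylic ester. The step needs chemoselectivity for the alkyne over the trisubstituted alkene, the ester and the silyl ether, which the much stronger binding and faster insertion of an alkyne at cobalt should secure. Regiochemistry is moot because 7 is symmetrical, so either orientation of insertion gives 21.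

**Step 12**
Reactants: 21 (R)-1-(5,8-dimethoxy-1,4-dioxo-1,4-dihydronaphthalen-2-yl)-4-methylpent-3-en-1-yl 3-methyl-3-(triethylsilyloxy)butanoate
Product: 22 (R)-1-(5,8-dihydroxy-1,4-dioxo-1,4-dihydronaphthalen-2-yl)-4-methylpent-3-en-1-yl 3-methyl-3-(triethylsilyloxy)butanoate
Conditions: MgI2·OEt2 (5 equiv), toluene–Et2O, rt → 45 °C, dark; aq. NH4Cl/Na2S2O3
Reagents that add atoms: none
Why: Chelation-assisted aryl methyl ether cleavage: magnesium binds between each quinone carbonyl and its peri methoxy oxygen and iodide removes the methyl group by SN2, an activation mode not open to the ester or the silyl ether.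

**Step 13**
Reactants: 22 (R)-1-(5,8-dihydroxy-1,4-dioxo-1,4-dihydronaphthalen-2-yl)-4-methylpent-3-en-1-yl 3-methyl-3-(triethylsilyloxy)butanoate
Product: 23 beta-HIVS, (R)-1-(5,8-dihydroxy-1,4-dioxo-1,4-dihydronaphthalen-2-yl)-4-methylpent-3-en-1-yl 3-hydroxy-3-methylbutanoate
Conditions: HF·pyridine, pyridine–THF, 0 °C → rt
Reagents that add atoms: none
Why: Fluoride-driven cleavage of the Si–O bond (silyl ether deprotection) under buffered, mildly acidic conditions that the naphthazarin, the ester and the alkene should tolerate.

**Compound list**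
1 | 2-bromo-1,4-dimethoxybenzene | COc1ccc(OC)c(Br)c1 | starting material
2 | 1,1-dimethoxyethene | C=C(OC)OC | starting material
3 | 3,6-dimethoxybenzyne | COC1=CC=C(OC)C#C1 | intermediate
4 | 3,6-dimethoxybenzocyclobuten-1(2H)-one dimethyl ketal | COc1ccc(OC)c2c1CC2(OC)OC | intermediate
5 | 3,6-dimethoxybenzocyclobuten-1(2H)-one | COc1ccc(OC)c2c1CC2=O | intermediate
6 | 2,2-dibromo-3,6-dimethoxybenzocyclobuten-1(2H)-one | COc1ccc(OC)c2c1C(Br)(Br)C2=O | intermediate
7 | 3,6-dimethoxybenzocyclobutene-1,2-dione | COc1ccc(OC)c2c1C(=O)C2=O | intermediate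
8 | 4-methylpent-3-enoic acid | CC(C)=CCC(=O)O | starting material
9 | N-methoxy-N,4-dimethylpent-3-enamide | CC(C)=CCC(=O)N(C)OC | intermediate
10 | ethynyltrimethylsilane | C#C[Si](C)(C)C | starting material
11 | lithium (trimethylsilyl)acetylide | [Li]C#C[Si](C)(C)C | intermediate
12 | 6-methyl-1-(trimethylsilyl)hept-5-en-1-yn-3-one | CC(C)=CCC(=O)C#C[Si](C)(C)C | intermediate
13 | (R)-6-methyl-1-(trimethylsilyl)hept-5-en-1-yn-3-ol | CC(C)=CC[C@@H](O)C#C[Si](C)(C)C | intermediate
14 | (R)-6-methylhept-5-en-1-yn-3-ol | CC(C)=CC[C@@H](O)C#C | intermediate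
15 | 3-hydroxy-3-methylbutanoic acid | CC(C)(O)CC(=O)O | starting material
16 | triethylsilyl 3-methyl-3-(triethylsilyloxy)butanoate | CC[Si](CC)(CC)OC(=O)CC(C)(C)O[Si](CC)(CC)CC | intermediate
17 | 3-methyl-3-(triethylsilyloxy)butanoic acid | CC[Si](CC)(CC)OC(C)(C)CC(=O)O | intermediate
18 | (R)-6-methylhept-5-en-1-yn-3-yl 3-methyl-3-(triethylsilyloxy)butanoate | CC(C)=CC[C@@H](OC(=O)CC(C)(C)O[Si](CC)(CC)CC)C#C | intermediate
19 | chlorobis(triphenylphosphine)(3,6-dimethoxyphthaloyl)cobalt, trivalent cobalt metallacycle | COc1ccc(OC)c2c1C(=O)[Co-2](Cl)([P+](c1ccccc1)(c1ccccc1)c1ccccc1)([P+](c1ccccc1)(c1ccccc1)c1ccccc1)C2=O | intermediate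
20 | chloro(dimethylglyoxime)(pyridine)(3,6-dimethoxyphthaloyl)cobalt, trivalent cobalt metallacycle | COc1ccc(OC)c2c1C(=O)[Co-3]1(Cl)([n+]3ccccc3)([N+](O)=C(C)C(C)=[N+]1O)C2=O | intermediate
21 | (R)-1-(5,8-dimethoxy-1,4-dioxo-1,4-dihydronaphthalen-2-yl)-4-methylpent-3-en-1-yl 3-methyl-3-(triethylsilyloxy)butanoate | CC(C)=CC[C@@H](OC(=O)CC(C)(C)O[Si](CC)(CC)CC)C1=CC(=O)c2c(OC)ccc(OC)c2C1=O | intermediate
22 | (R)-1-(5,8-dihydroxy-1,4-dioxo-1,4-dihydronaphthalen-2-yl)-4-methylpent-3-en-1-yl 3-methyl-3-(triethylsilyloxy)butanoate | CC(C)=CC[C@@H](OC(=O)CC(C)(C)O[Si](CC)(CC)CC)C1=CC(=O)c2c(O)ccc(O)c2C1=O | intermediate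
23 | beta-HIVS, (R)-1-(5,8-dihydroxy-1,4-dioxo-1,4-dihydronaphthalen-2-yl)-4-methylpent-3-en-1-yl 3-hydroxy-3-methylbutanoate | CC(C)=CC[C@@H](OC(=O)CC(C)(C)O)C1=CC(=O)c2c(O)ccc(O)c2C1=O | target

**Step count**
Total: 13 steps. Longest linear sequence: 8 steps (steps 5, 6, 7, 8, 10, 11, 12, 13, from 4-methylpent-3-enoic acid).

**Steps most likely to fail**

1. Step 11. In the telescoped sequence the liberated triphenylphosphine may compete with the alkyne for the vacant site on cobalt. The metallacycle may then decompose, or the terminal alkyne oligomerise, before insertion takes place. The fallback builds ring A by a Moore rearrangement instead; it sets out from alcohol 14 and dione 7 and comes back at 21. Silylation of 14 (TBSCl, imidazole, DMF) should give (R)-tert-butyldimethyl[(6-methylhept-5-en-1-yn-3-yl)oxy]silane F1. Its lithium acetylide (n-BuLi, THF, −78 °C; aq. NH4Cl quench) should add once to a carbonyl of 7 to give 2-[(R)-3-(tert-butyldimethylsilyloxy)-6-methylhept-5-en-1-yn-1-yl]-2-hydroxy-3,6-dimethoxybenzocyclobuten-1(2H)-one F2, formed as a mixture of epimers at the new carbinol carbon, which is of no consequence. Heating F2 in p-xylene at about 140 °C should open the four-membered ring to an ene-yne-ketene, which closes to a six-membered diradical and, after hydrogen transfer from the hydroxyl group, gives (R)-2-[1-(tert-butyldimethylsilyloxy)-4-methylpent-3-en-1-yl]-5,8-dimethoxynaphthalene-1,4-dione F3. HF·pyridine should then release (R)-2-(1-hydroxy-4-methylpent-3-en-1-yl)-5,8-dimethoxynaphthalene-1,4-dione F4, and Steglich esterification of F4 with acid 17 (DCC, DMAP, CH2Cl2) returns to 21.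

2. Step 12. The second ether cleavage may stall at the mono-phenol stage. Magnesium coordination together with iodide may also displace or eliminate the C1' acyloxy group, or reduce the quinone. The fallback removes the methyl groups oxidatively; it sets out from 21 and comes back at target 23. HF·pyridine first removes the silyl group to give (R)-1-(5,8-dimethoxy-1,4-dioxo-1,4-dihydronaphthalen-2-yl)-4-methylpent-3-en-1-yl 3-hydroxy-3-methylbutanoate F5. Oxidative demethylation of ring B with divalent silver oxide AgO in 6 M HNO3/acetone at 0 °C should give (R)-4-methyl-1-(1,4,5,8-tetraoxo-1,4,5,8-tetrahydronaphthalen-2-yl)pent-3-en-1-yl 3-hydroxy-3-methylbutanoate F6, and brief two-electron reduction of this diquinone with aqueous Na2S2O4 should deliver the naphthazarin 23.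

3. Step 3. Hydrogen abstraction from the already brominated and hindered C2 may stall at the monobromide, ionic bromination of the electron-rich ring may compete, and the gem-dibromide may open the four-membered ring in the silver-assisted hydrolysis of step 4. The fallback needs only one bromine and no gem-dihalide hydrolysis; it sets out from ketone 5 and comes back at dione 7. One equivalent of NBS under the same radical conditions should give 2-bromo-3,6-dimethoxybenzocyclobuten-1(2H)-one F7. AgNO3 in MeCN should convert it into 3,6-dimethoxy-2-oxo-1,2-dihydrobenzocyclobuten-1-yl nitrate F8, and NaOAc in DMSO at rt should then eliminate nitrite from the nitrate ester (Kornblum-type oxidation) to give 7.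

**Further compounds**
F1 | step 11 | (R)-tert-butyldimethyl[(6-methylhept-5-en-1-yn-3-yl)oxy]silane | CC(C)=CC[C@@H](O[Si](C)(C)C(C)(C)C)C#C
F2 | step 11 | 2-[(R)-3-(tert-butyldimethylsilyloxy)-6-methylhept-5-en-1-yn-1-yl]-2-hydroxy-3,6-dimethoxybenzocyclobuten-1(2H)-one (epimers at C2) | CC(C)=CC[C@@H](O[Si](C)(C)C(C)(C)C)C#CC1(O)C(=O)c2c(OC)ccc(OC)c21
F3 | step 11 | (R)-2-[1-(tert-butyldimethylsilyloxy)-4-methylpent-3-en-1-yl]-5,8-dimethoxynaphthalene-1,4-dione | CC(C)=CC[C@@H](O[Si](C)(C)C(C)(C)C)C1=CC(=O)c2c(OC)ccc(OC)c2C1=O
F4 | step 11 | (R)-2-(1-hydroxy-4-methylpent-3-en-1-yl)-5,8-dimethoxynaphthalene-1,4-dione | CC(C)=CC[C@@H](O)C1=CC(=O)c2c(OC)ccc(OC)c2C1=O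
F5 | step 12 | (R)-1-(5,8-dimethoxy-1,4-dioxo-1,4-dihydronaphthalen-2-yl)-4-methylpent-3-en-1-yl 3-hydroxy-3-methylbutanoate | CC(C)=CC[C@@H](OC(=O)CC(C)(C)O)C1=CC(=O)c2c(OC)ccc(OC)c2C1=O
F6 | step 12 | (R)-4-methyl-1-(1,4,5,8-tetraoxo-1,4,5,8-tetrahydronaphthalen-2-yl)pent-3-en-1-yl 3-hydroxy-3-methylbutanoate | CC(C)=CC[C@@H](OC(=O)CC(C)(C)O)C1=CC(=O)C2=C(C1=O)C(=O)C=CC2=O
F7 | step 3 | 2-bromo-3,6-dimethoxybenzocyclobuten-1(2H)-one (racemic) | COc1ccc(OC)c2c1C(Br)C2=O
F8 | step 3 | 3,6-dimethoxy-2-oxo-1,2-dihydrobenzocyclobuten-1-yl nitrate (racemic) | COc1ccc(OC)c2c1C(O[N+](=O)[O-])C2=O
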